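## Retrosynthetic overview

1. GA36 ⇐ periodate cleavage of an α-ketol bridge C4–C19(=O)–C20H(OH)–C10, which delivers the 19-acid and the 20-aldehyde in one cut.
2. Ketol ⇐ enolate hydroxylation of the 19,20-bridged cyclopentanone ⇐ reductive opening (C20–C1 bond) of a cyclopropyl ketone.
3. Key step: intramolecular [2+1] carbenoid cycloaddition of a 19-diazoketone onto a 1(10)-alkene, which forms the C10–C20 bond and sets the C10 quaternary centre from the α face.
4. Diazoketone ⇐ 1(10)-ene-19-acid ⇐ palladium-catalysed hydride opening of the allylic 19,10-lactone of the gibberellin GA7, which supplies C3, C4, C5, C6, C8, C9 and C13.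
5. Ring order: rings A to D are bought; the cyclopropane and the C4–C19–C20–C10–C5 cyclopentanone form together in the key step, then the cyclopropane is opened and the cyclopentanone is cleaved.

Assumption: the gibberellin GA7 (fermentation product, sold pure and as the GA4/GA7 agrochemical mixture) is taken as the commercial chiral starting material, and GA36 is drawn as its open 20-aldehyde form, which equilibrates with the 19,20-lactol.

## Route

Step 1
Reactants: 1 GA7; 2 chloromethyl methyl ether
Product: 3 GA7 3-O-methoxymethyl ether 7-methoxymethyl ester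
Conditions: MOMCl (3 equiv), i-Pr2NEt (4 equiv), CH2Cl2, 0 °C → rt
Reagents that add atoms: chloromethyl methyl ether, COCCl
Why: O-alkylation of the 7-carboxylate and of the hindered allylic 3β-hydroxyl with the same reagent gives the MOM ester and MOM ether in one operation (acetal protection) without touching any stereocentre or the lactone.

Step 2
Reactants: 3 GA7 3-O-methoxymethyl ether 7-methoxymethyl ester
Product: 5 ring-opened 19-acid (3β-(methoxymethoxy)-20-norgibberella-1(10),16-diene-7,19-dioic acid 7-methoxymethyl ester), via tributylstannyl 19-carboxylate 4 (not isolated)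
Conditions: Pd(PPh3)4 (5 mol %), Bu3SnH (1.3 equiv, slow addition), THF, rt; then AcOH
Reagents that add atoms: none
Why: Tsuji–Trost-type ionisation of the strained tertiary allylic lactone by zerovalent palladium gives a C10–C1–C2 π-allyl complex, and hydride passed from tin through palladium goes to the less substituted terminus C2 (hydride sources other than formate favour the more substituted alkene), so the 1(10)-ene and only the 19-acid are released while the MOM ester and the 16-ene are untouched.

Step 3
Reactants: 5 ring-opened 19-acid; 6 diazomethane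
Product: 8 methoxymethyl 19-(diazomethyl)-3β-(methoxymethoxy)-19-oxo-20-norgibberella-1(10),16-dien-7-oate, via 19-acid chloride 7 (not isolated)
Conditions: 1-chloro-N,N,2-trimethylprop-1-en-1-amine, CH2Cl2, 0 °C → rt; then CH2N2 (excess, Et2O, freshly made from N-methyl-N-nitroso-p-toluenesulfonamide/KOH), 0 °C
Reagents that add atoms: diazomethane, C=[N+]=[N-]; 1-chloro-N,N,2-trimethylprop-1-en-1-amine, CC(C)=C(Cl)N(C)C (supplies only the chlorine of the non-isolated 7, which is lost again)
Why: the α-chloroenamine makes the neopentyl acid chloride under neutral conditions that spare both acetals, and acylation of diazomethane (first stage of an Arndt–Eistert sequence) gives the diazoketone, with a second equivalent of diazomethane taking up the HCl.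

Step 4
Reactants: 8 19-diazomethyl ketone
Product: 9 cyclopropyl ketone (methoxymethyl 3β-(methoxymethoxy)-19-oxo-1α,20:19,20-dicyclogibberell-16-en-7-oate; the C20 methine is bonded to C19, C10 and C1 on the α face)
Conditions: Cu(acac)2 (5 mol %), toluene, 100 °C, slow addition at high dilution
Reagents that add atoms: none
Why: intramolecular [2+1] cycloaddition of the copper carbenoid to the 1(10)-alkene (carbenoid cyclopropanation) forms the C10–C20 bond, and because the C19 tether is α on C4 it can only reach the α face, which fixes the new C10 quaternary centre, C1 and C20 in a tricyclo[3.2.1.0(2,7)]octan-6-one array; the 3β-OMOM oxygen lies on the opposite face and cannot intercept the carbenoid.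

Step 5
Reactants: 9 cyclopropyl ketone
Product: 10 methoxymethyl 3β-(methoxymethoxy)-19-oxo-19,20-cyclogibberell-16-en-7-oate (C4–C19(=O)–C20H2–C10 bridge on the α face)
Conditions: SmI2 (2.5 equiv), THF/HMPA, t-BuOH (2 equiv), −78 °C
Reagents that add atoms: none
Why: ketyl-type electron-transfer cleavage of the cyclopropyl ketone breaks the C20–C1 bond, the one aligned with the carbonyl π system (the C20–C10 bond lies in the cyclopentanone plane), giving the bicyclo[3.2.1]octan-6-one with C1 as CH2 and C10 unchanged, while divalent samarium spares ester, acetals and the 16-ene.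

Step 6
Reactants: 10 19,20-bridged ketone; 11 racemic trans-3-phenyl-2-(phenylsulfonyl)oxaziridine
Product: 13 methoxymethyl 20-hydroxy-3β-(methoxymethoxy)-19-oxo-19,20-cyclogibberell-16-en-7-oate (both C20 epimers), via potassium enolate 12 (not isolated)
Conditions: KN(SiMe3)2 (1.1 equiv), THF, −78 °C; then 11; AcOH quench
Reagents that add atoms: 3-phenyl-2-(phenylsulfonyl)oxaziridine, O=S(=O)(c1ccccc1)N1OC1c1ccccc1
Why: only C20 can enolise (C4 is quaternary) and the ketone is far more acidic than the hindered C6–H of the ester, so Davis enolate hydroxylation gives the α-ketol without epoxidising the 16-ene; the new C20 carbinol centre is irrelevant because C20 ends as the aldehyde.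

Step 7
Reactants: 13 protected α-ketol
Product: 14 3β,20-dihydroxy-19-oxo-19,20-cyclogibberell-16-en-7-oic acid (both C20 epimers)
Conditions: Me2BBr (6 equiv), CH2Cl2, −78 °C; then THF/aq NaHCO3, 0 °C
Reagents that add atoms: none
Why: Guindon-type acetal cleavage by dimethylboron bromide converts MOM ether and MOM ester into bromomethyl derivatives that hydrolyse on work-up, at −78 °C and without protic acid (which would isomerise the 16-ene) or strong base (which would trigger retro-aldol at C3–C4).

Step 8
Reactants: 14 deprotected α-ketol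
Product: 15 GA36
Conditions: NaIO4 (1.5 equiv), THF/H2O (pH 5 buffer), rt
Reagents that add atoms: sodium periodate, [Na+].[O-]I(=O)(=O)=O (net donor of the one oxygen gained); water, O (enters mechanistically through the ketone hydrate)
Why: Malaprade-type periodate cleavage of the α-ketol through its hydrate cuts C19–C20 to give the 19-carboxylic acid on C4 and the 20-aldehyde on C10 directly, and the non-enolisable aldehyde, the 3β-hydroxyl and the 16-ene are inert.

## Compound list

1 | GA7 (3β-hydroxy-20-norgibberella-1,16-diene-7,19-dioic acid 19,10α-lactone) | C=C1C[C@]23C[C@H]1CC[C@H]2[C@]14C=C[C@H](O)[C@@](C)(C(=O)O4)[C@H]1[C@@H]3C(=O)O | starting material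
2 | chloromethyl methyl ether | COCCl | starting material
3 | GA7 3-O-methoxymethyl ether 7-methoxymethyl ester | C=C1C[C@]23C[C@H]1CC[C@H]2[C@]14C=C[C@H](OCOC)[C@@](C)(C(=O)O4)[C@H]1[C@@H]3C(=O)OCOC | intermediate
4 | tributylstannyl 19-carboxylate of 5 | C=C1C[C@]23C[C@H]1CC[C@H]2C1=CC[C@H](OCOC)[C@@](C)(C(=O)O[Sn](CCCC)(CCCC)CCCC)[C@H]1[C@@H]3C(=O)OCOC | intermediate (not isolated)
5 | ring-opened 19-acid (3β-(methoxymethoxy)-20-norgibberella-1(10),16-diene-7,19-dioic acid 7-methoxymethyl ester) | C=C1C[C@]23C[C@H]1CC[C@H]2C1=CC[C@H](OCOC)[C@@](C)(C(=O)O)[C@H]1[C@@H]3C(=O)OCOC | intermediate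
6 | diazomethane | C=[N+]=[N-] | starting material (reagent, generated from commercial N-methyl-N-nitroso-p-toluenesulfonamide)
7 | 19-acid chloride of 5 | C=C1C[C@]23C[C@H]1CC[C@H]2C1=CC[C@H](OCOC)[C@@](C)(C(Cl)=O)[C@H]1[C@@H]3C(=O)OCOC | intermediate (not isolated)
8 | methoxymethyl 19-(diazomethyl)-3β-(methoxymethoxy)-19-oxo-20-norgibberella-1(10),16-dien-7-oate | C=C1C[C@]23C[C@H]1CC[C@H]2C1=CC[C@H](OCOC)[C@@](C)(C(=O)C=[N+]=[N-])[C@H]1[C@@H]3C(=O)OCOC | intermediate
9 | cyclopropyl ketone, methoxymethyl 3β-(methoxymethoxy)-19-oxo-1α,20:19,20-dicyclogibberell-16-en-7-oate | C=C1C[C@]23C[C@H]1CC[C@H]2[C@]14[C@@H]5C[C@H](OCOC)[C@@](C)(C(=O)[C@H]45)[C@H]1[C@@H]3C(=O)OCOC | intermediate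
10 | methoxymethyl 3β-(methoxymethoxy)-19-oxo-19,20-cyclogibberell-16-en-7-oate | C=C1C[C@]23C[C@H]1CC[C@H]2[C@]14CC[C@H](OCOC)[C@@](C)(C(=O)C4)[C@H]1[C@@H]3C(=O)OCOC | intermediate
11 | racemic trans-3-phenyl-2-(phenylsulfonyl)oxaziridine (Davis reagent) | O=S(=O)(c1ccccc1)N1OC1c1ccccc1 | starting material
12 | potassium 19(20)-enolate of 10 | C=C1C[C@]23C[C@H]1CC[C@H]2[C@]14CC[C@H](OCOC)[C@@](C)(C([O-])=C4)[C@H]1[C@@H]3C(=O)OCOC.[K+] | intermediate (not isolated)
13 | methoxymethyl 20-hydroxy-3β-(methoxymethoxy)-19-oxo-19,20-cyclogibberell-16-en-7-oate (both C20 epimers) | C=C1C[C@]23C[C@H]1CC[C@H]2[C@]14CC[C@H](OCOC)[C@@](C)(C(=O)C4O)[C@H]1[C@@H]3C(=O)OCOC | intermediate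
14 | 3β,20-dihydroxy-19-oxo-19,20-cyclogibberell-16-en-7-oic acid (both C20 epimers) | C=C1C[C@]23C[C@H]1CC[C@H]2[C@]14CC[C@H](O)[C@@](C)(C(=O)C4O)[C@H]1[C@@H]3C(=O)O | intermediate
15 | GA36 (3β-hydroxy-20-oxogibberell-16-ene-7,19-dioic acid, open 20-aldehyde form) | C=C1C[C@]23C[C@H]1CC[C@H]2[C@]1(C=O)CC[C@H](O)[C@@](C)(C(=O)O)[C@H]1[C@@H]3C(=O)O | target

## Step count and risks

Total step count: 8. Longest linear sequence: 8 (fully linear from 1).

**Step 2 (regiochemistry of hydride delivery to the π-allyl, and ionisation of a hindered tertiary lactone).** The fallback sets out from 1 and comes back at 5. Free GA7 is reduced with Li in NH3/THF at −78 °C, where the 7-carboxylate and 3-alkoxide are inert. Electron transfer cleaves the allylic C10–O bond and the allyl anion is protonated at C2, giving 3β-hydroxy-20-norgibberella-1(10),16-diene-7,19-dioic acid F1. Iodolactonisation (I2, NaHCO3, THF/H2O) is expected to close the α 19-acid onto C10 and re-form the natural γ-lactone; the 7-carboxylate could only close to a more strained 2-oxabicyclo[2.2.1]heptanone across ring B. It gives 1β-iodo-3β-hydroxy-20-norgibberell-16-ene-7,19-dioic acid 19,10α-lactone F2, which masks the 19-acid. MOMCl/i-Pr2NEt then gives its 3-O-methoxymethyl ether 7-methoxymethyl ester F3. Zn dust in AcOH/THF performs anti reductive elimination of the 1β-iodide and the 10α-carboxylate, regenerating the 1(10)-ene and the free 19-acid, which is 5.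

**Step 5 (chemoselectivity and bond selectivity of the electron-transfer opening next to an ester).** The fallback sets out from 9 and comes back at 10. The MOM ester alone is cleaved with MgBr2·OEt2 in Et2O at rt (chelation to the ester carbonyl makes it more labile than the MOM ether) to give the cyclopropyl keto acid 3β-(methoxymethoxy)-19-oxo-1α,20:19,20-dicyclogibberell-16-en-7-oic acid F4. With the acid protected as its carboxylate, the classical Li/NH3/t-BuOH reduction at −78 °C (NH4Cl quench) opens the C20–C1 bond and gives 3β-(methoxymethoxy)-19-oxo-19,20-cyclogibberell-16-en-7-oic acid F5. Re-esterification with MOMCl/i-Pr2NEt returns 10.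

**Step 6 (competing ester deprotonation, or addition of the enolate to the sulfonimine by-product).** The fallback sets out from 10 and comes back at 13. The enolate is trapped with Me3SiCl (KN(SiMe3)2, THF, −78 °C) as the trimethylsilyl enol ether methoxymethyl 3β-(methoxymethoxy)-19-(trimethylsilyloxy)-19,20-cyclogibberella-16,19(20)-dien-7-oate F6. One equivalent of dimethyldioxirane in acetone/CH2Cl2 at −78 °C epoxidises the electron-rich enol ether much faster than the 16-ene, giving the silyloxy epoxide methoxymethyl 19,20-epoxy-3β-(methoxymethoxy)-19-(trimethylsilyloxy)-19,20-cyclogibberell-16-en-7-oate F7, which is not isolated. Dilute aqueous citric acid in THF opens it to 13 (Rubottom oxidation).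

## Further compounds

F1 | step 2 | 3β-hydroxy-20-norgibberella-1(10),16-diene-7,19-dioic acid | C=C1C[C@]23C[C@H]1CC[C@H]2C1=CC[C@H](O)[C@@](C)(C(=O)O)[C@H]1[C@@H]3C(=O)O
F2 | step 2 | 1β-iodo-3β-hydroxy-20-norgibberell-16-ene-7,19-dioic acid 19,10α-lactone | C=C1C[C@]23C[C@H]1CC[C@H]2[C@]14[C@H](I)C[C@H](O)[C@@](C)(C(=O)O4)[C@H]1[C@@H]3C(=O)O
F3 | step 2 | 3-O-methoxymethyl ether 7-methoxymethyl ester of F2 | C=C1C[C@]23C[C@H]1CC[C@H]2[C@]14[C@H](I)C[C@H](OCOC)[C@@](C)(C(=O)O4)[C@H]1[C@@H]3C(=O)OCOC
F4 | step 5 | 3β-(methoxymethoxy)-19-oxo-1α,20:19,20-dicyclogibberell-16-en-7-oic acid | C=C1C[C@]23C[C@H]1CC[C@H]2[C@]14[C@@H]5C[C@H](OCOC)[C@@](C)(C(=O)[C@H]45)[C@H]1[C@@H]3C(=O)O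
F5 | step 5 | 3β-(methoxymethoxy)-19-oxo-19,20-cyclogibberell-16-en-7-oic acid | C=C1C[C@]23C[C@H]1CC[C@H]2[C@]14CC[C@H](OCOC)[C@@](C)(C(=O)C4)[C@H]1[C@@H]3C(=O)O
F6 | step 6 | methoxymethyl 3β-(methoxymethoxy)-19-(trimethylsilyloxy)-19,20-cyclogibberella-16,19(20)-dien-7-oate | C=C1C[C@]23C[C@H]1CC[C@H]2[C@]14CC[C@H](OCOC)[C@@](C)(C(O[Si](C)(C)C)=C4)[C@H]1[C@@H]3C(=O)OCOC
F7 | step 6 | methoxymethyl 19,20-epoxy-3β-(methoxymethoxy)-19-(trimethylsilyloxy)-19,20-cyclogibberell-16-en-7-oate | C=C1C[C@]23C[C@H]1CC[C@H]2[C@]14CC[C@H](OCOC)[C@@](C)(C5(O[Si](C)(C)C)OC54)[C@H]1[C@@H]3C(=O)OCOC
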